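**Plan**

1. Retrosynthesis cuts C6–C1'' (prenyl, ring A) and C2'–C1''' (geranyl, ring B) in one operation, then the two tertiary aryl ether bonds O5–C and O3'–C, and last the 7-O–CH3 bond, which leads back to (S)-hesperetin.
2. Enabling feature: each chain sits on an aromatic CH carbon ortho to a free phenol, C6 beside O5 on ring A and C2' beside O3' on ring B. The second ortho carbon of each oxygen is blocked (ring-fusion C4a; C4' bearing OMe), so each chain is the retron of an O→C aryl Claisen shift of a tertiary allyl ether.
3. Forward: no ring is built, since rings A, B and C come intact from hesperetin. The chain is joined as O7-methyl, then O3'-dehydrolinalyl, then O5-dimethylpropargyl; both alkynes are semi-reduced and one thermolysis moves both allyl units from oxygen to carbon.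
4. Stereochemistry: C2 (S) comes from the chiral pool and is protected by keeping free base away once ring A has no ionisable OH. The C2'''=C3''' E geometry is set in the chair transition state of the ring-B shift.

Key step: step 5

Assumptions: (S)-hesperetin of high enantiomeric purity is taken as purchasable, and its ee would be checked by chiral HPLC at 2 and at 8. Dehydrolinalool is used as the racemate, so 4, 5, 8, 9, 10 and 11 are epimer mixtures at the ether carbon; this centre becomes the sp2 carbon C3''' in step 5, so the mixture is of no consequence. Flavanone locants are used throughout (C1''–C5'' prenyl, C1'''–C10''' geranyl).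

**Route**

Step 1
Reactants: 1 (S)-hesperetin
Product: 2 (2S)-7-O-methylhesperetin [(2S)-5-hydroxy-2-(3-hydroxy-4-methoxyphenyl)-7-methoxychroman-4-one]
Conditions: MeI (1.05 equiv), K2CO3 (1.0 equiv), acetone, 0 °C → rt
Reagents that add atoms: iodomethane, CI
Why: Williamson methylation; the 7-OH para to the C4 carbonyl is the most acidic phenol (5-OH is chelated, 3'-OH is an ordinary phenol), so one equivalent of carbonate ionises it alone, and a phenoxide on ring A disfavours retro-oxa-Michael opening, so C2 should keep its configuration.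

Step 2
Reactants: 2 (2S)-7-O-methylhesperetin; 3 (±)-dehydrolinalool (3,7-dimethyloct-6-en-1-yn-3-ol)
Product: 5 (2S)-5-hydroxy-7-methoxy-2-[4-methoxy-3-(3,7-dimethyloct-6-en-1-yn-3-yloxy)phenyl]chroman-4-one, via dehydrolinalyl trifluoroacetate 4 (not isolated)
Conditions: 3, TFAA, DBU, MeCN, −5 °C; then added to 2, DBU (1.1 equiv), CuCl2·2H2O (1 mol %), MeCN, −5 → 0 °C
Reagents that add atoms: none
Why: Copper-catalysed propargylic etherification of a phenol with a tertiary propargylic trifluoroacetate (via a copper allenylidene); only the unchelated 3'-phenoxide is nucleophilic enough at this temperature, while the hydrogen-bonded, peri-hindered 5-OH stays free.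

Step 3
Reactants: 5 the 3'-O-dehydrolinalyl ether; 6 2-methylbut-3-yn-2-ol
Product: 8 (2S)-7-methoxy-5-(2-methylbut-3-yn-2-yloxy)-2-[4-methoxy-3-(3,7-dimethyloct-6-en-1-yn-3-yloxy)phenyl]chroman-4-one, via 2-methylbut-3-yn-2-yl trifluoroacetate 7 (not isolated)
Conditions: 6, TFAA, DBU, MeCN, −5 °C; then excess added to 5, DBU (1.1 equiv), CuCl2·2H2O (2 mol %), MeCN, 0 °C, N2; unreacted 5 recycled
Reagents that add atoms: none
Why: The same copper-catalysed propargylic etherification; with O3' capped, stoichiometric DBU breaks the O5–H···O=C4 chelate and the phenoxide captures the small, highly electrophilic copper allenylidene, and since DBU ends as its trifluoroacetate salt little free base is left to open the pyranone of the now fully etherified ring A.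

Step 4
Reactants: 8 the bis-propargyl ether
Product: 9 (2S)-7-methoxy-5-(2-methylbut-3-en-2-yloxy)-2-[4-methoxy-3-(3,7-dimethylocta-1,6-dien-3-yloxy)phenyl]chroman-4-one
Conditions: H2 (1 atm, 2 equiv uptake), Lindlar catalyst, quinoline, EtOAc, rt; filtered through Celite, concentrated below 30 °C, used crude
Reagents that add atoms: none
Why: Lindlar semi-hydrogenation stops both terminal alkynes at the vinyl stage and leaves the trisubstituted olefin, the aryl ketone and the benzylic C2–O1 bond alone; the acid-labile bis-ether is not exposed to silica.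

Step 5
Reactants: 9 the 5-O-(1,1-dimethylallyl) 3'-O-linalyl bis-ether
Product: 13 CNP0241771.1 [(2S)-2-{2-[(2E)-3,7-dimethylocta-2,6-dienyl]-3-hydroxy-4-methoxyphenyl}-5-hydroxy-7-methoxy-6-(3-methylbut-2-enyl)chroman-4-one], via ring-A ortho-dienone 10 (not isolated), via 6-prenyl 3'-O-linalyl ether 11 (not isolated), via ring-B ortho-dienone 12 (not isolated)
Conditions: degassed o-xylene (0.02 M), 130 °C, N2, no base; AgNO3–SiO2 chromatography
Reagents that add atoms: none
Why: Each tertiary allyl aryl ether undergoes a concerted chair [3,3] shift (aryl Claisen) that bonds its unsubstituted vinyl terminus to the free ortho carbon, C1'' to C6 in 10 and C1''' to C2' in 12, and each ortho-dienone then enolises to the phenol; the closest known reaction is the thermal rearrangement of aryl 1,1-dimethylallyl ethers to ortho-prenylphenols. No ring is closed and no stereocentre is created: the epimeric ether carbon becomes sp2 C3''', and C2 is not involved because the medium is neutral and the pyranone cannot open. Regiochemistry is fixed by the substrate: O5 has C6 as its only ortho CH (the other ortho carbon is C4a), and the C6 dienone carries a primary prenyl group that should enolise faster than it could Cope-shift to C8, while at ring B the second ortho carbon C4' bears OMe, so the allyl unit goes to C2'. The one selectivity not fixed by connectivity is the C2'''=C3''' geometry, which requires homoprenyl rather than methyl in the pseudo-equatorial site of the chair; this preference should be modest, so a minor 2'-neryl (Z) isomer is expected and is removed on silver-nitrate silica. The order of the two shifts is immaterial; the peri-compressed ring-A ether is written as the faster one.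

**Compound list**

1 | (S)-hesperetin, (2S)-5,7-dihydroxy-2-(3-hydroxy-4-methoxyphenyl)chroman-4-one | COc1ccc([C@@H]2CC(=O)c3c(O)cc(O)cc3O2)cc1O | starting material
2 | (2S)-7-O-methylhesperetin | COc1ccc([C@@H]2CC(=O)c3c(O)cc(OC)cc3O2)cc1O | intermediate
3 | (±)-dehydrolinalool, 3,7-dimethyloct-6-en-1-yn-3-ol | C#CC(C)(O)CCC=C(C)C | starting material
4 | 3,7-dimethyloct-6-en-1-yn-3-yl trifluoroacetate (dehydrolinalyl trifluoroacetate) | C#CC(C)(OC(=O)C(F)(F)F)CCC=C(C)C | intermediate
5 | (2S)-7-O-methylhesperetin 3'-O-(3,7-dimethyloct-6-en-1-yn-3-yl) ether | COc1ccc([C@@H]2CC(=O)c3c(O)cc(OC)cc3O2)cc1OC(C)(C#C)CCC=C(C)C | intermediate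
6 | 2-methylbut-3-yn-2-ol | C#CC(C)(C)O | starting material
7 | 2-methylbut-3-yn-2-yl trifluoroacetate | C#CC(C)(C)OC(=O)C(F)(F)F | intermediate
8 | (2S)-7-O-methylhesperetin 5-O-(2-methylbut-3-yn-2-yl) 3'-O-(3,7-dimethyloct-6-en-1-yn-3-yl) bis-ether | COc1ccc([C@@H]2CC(=O)c3c(OC(C)(C)C#C)cc(OC)cc3O2)cc1OC(C)(C#C)CCC=C(C)C | intermediate
9 | (2S)-7-O-methylhesperetin 5-O-(1,1-dimethylallyl) 3'-O-linalyl bis-ether | COc1ccc([C@@H]2CC(=O)c3c(OC(C)(C)C=C)cc(OC)cc3O2)cc1OC(C)(C=C)CCC=C(C)C | intermediate
10 | ring-A ortho-dienone: 6-prenyl-6H-5-oxo tautomer, 3'-O-linalyl ether intact | COc1ccc([C@@H]2CC(=O)C3=C(C=C(OC)C(CC=C(C)C)C3=O)O2)cc1OC(C)(C=C)CCC=C(C)C | intermediate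
11 | (2S)-5-hydroxy-7-methoxy-6-(3-methylbut-2-enyl)-2-[4-methoxy-3-(3,7-dimethylocta-1,6-dien-3-yloxy)phenyl]chroman-4-one | COc1ccc([C@@H]2CC(=O)c3c(cc(OC)c(CC=C(C)C)c3O)O2)cc1OC(C)(C=C)CCC=C(C)C | intermediate
12 | ring-B ortho-dienone: 2'-[(E)-geranyl]-2'H-3'-oxo tautomer of the 6-prenyl flavanone | COC1=CC=C([C@@H]2CC(=O)c3c(cc(OC)c(CC=C(C)C)c3O)O2)C(C/C=C(\C)CCC=C(C)C)C1=O | intermediate
13 | CNP0241771.1, (2S)-2-{2-[(2E)-3,7-dimethylocta-2,6-dienyl]-3-hydroxy-4-methoxyphenyl}-5-hydroxy-7-methoxy-6-(3-methylbut-2-enyl)chroman-4-one | COc1ccc([C@@H]2CC(=O)c3c(cc(OC)c(CC=C(C)C)c3O)O2)c(C/C=C(\C)CCC=C(C)C)c1O | target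

**Count**

Total steps: 5. Longest linear sequence: 5 steps (1 → 2 → 5 → 8 → 9 → 13).

**Steps most likely to fail**

1. Step 3. The hydrogen-bonded, peri-hindered 5-hydroxyl may be alkylated incompletely, and once ring A carries no free OH the base may open the pyranone and erode the C2 configuration. Fallback: set out from 5 and place a primary allyl group on O5 under neutral Mitsunobu conditions (allyl alcohol, PPh3, DIAD, THF), which should give the 5-O-allyl 3'-O-dehydrolinalyl ether F1. Lindlar semi-hydrogenation of its single alkyne gives the 5-O-allyl 3'-O-linalyl bis-ether F2. A Eu(fod)3-assisted double Claisen shift (toluene, 80–110 °C; the lanthanide held at O4/O5 accelerates the 5-O-allyl shift to C6) gives 6-allyl-2'-geranyl-7-O-methylhesperetin F3. Cross-metathesis of the terminal allyl group with 2-methylbut-2-ene (Grubbs II, CH2Cl2, 40 °C) converts it to prenyl and returns to the route at 13.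

2. Step 5. The two chair transition states at ring B (methyl versus homoprenyl pseudo-axial) may be discriminated too weakly, so that the E and Z chains form in comparable amounts and resist separation; some para-migration to C6' is also possible. Fallback: set out from 2 and move both chains by an ion-pair [1,3] O→C shift that leaves the allyl double bond in place, so that the E geometry comes from geraniol. Mitsunobu etherification of the 3'-OH with geraniol gives the 3'-O-geranyl ether F4. A second Mitsunobu reaction with prenyl alcohol on the 5-OH gives the 5-O-prenyl 3'-O-geranyl bis-ether F5. Montmorillonite K10 in CH2Cl2 at 0 °C should then shift prenyl to C6 and geranyl to C2', returning at 13 after removal of C8 and C6' regioisomers by chromatography.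

3. Step 4. The new vinyl groups may be over-reduced, or the tertiary allyl aryl ethers may ionise or rearrange on the catalyst. Fallback: set out from 2 and install both ethers directly at the alkene oxidation level by branched-selective Tsuji–Trost O-allylation. Geranyl methyl carbonate with Pd2(dba)3 and a racemic diaminocyclohexane-derived bis(diphenylphosphinobenzamide) ligand in CH2Cl2 should give the 3'-O-linalyl ether F6. tert-Butyl 2-methylbut-3-en-2-yl carbonate with Pd(PPh3)4 in THF at 0 °C, with short contact time, then etherifies the 5-OH and returns to the route at 9.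

**Further compounds**

F1 | step 3 | (2S)-7-O-methylhesperetin 5-O-allyl 3'-O-(3,7-dimethyloct-6-en-1-yn-3-yl) bis-ether | COc1ccc([C@@H]2CC(=O)c3c(OCC=C)cc(OC)cc3O2)cc1OC(C)(C#C)CCC=C(C)C
F2 | step 3 | (2S)-7-O-methylhesperetin 5-O-allyl 3'-O-linalyl bis-ether | COc1ccc([C@@H]2CC(=O)c3c(OCC=C)cc(OC)cc3O2)cc1OC(C)(C=C)CCC=C(C)C
F3 | step 3 | (2S)-6-allyl-2'-[(E)-geranyl]-7-O-methylhesperetin | COc1ccc([C@@H]2CC(=O)c3c(cc(OC)c(CC=C)c3O)O2)c(C/C=C(\C)CCC=C(C)C)c1O
F4 | step 5 | (2S)-7-O-methylhesperetin 3'-O-[(E)-geranyl] ether | COc1ccc([C@@H]2CC(=O)c3c(O)cc(OC)cc3O2)cc1OC/C=C(\C)CCC=C(C)C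
F5 | step 5 | (2S)-7-O-methylhesperetin 5-O-prenyl 3'-O-[(E)-geranyl] bis-ether | COc1ccc([C@@H]2CC(=O)c3c(OCC=C(C)C)cc(OC)cc3O2)cc1OC/C=C(\C)CCC=C(C)C
F6 | step 4 | (2S)-7-O-methylhesperetin 3'-O-linalyl ether | COc1ccc([C@@H]2CC(=O)c3c(O)cc(OC)cc3O2)cc1OC(C)(C=C)CCC=C(C)C
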